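The cyclohexadiene is numbered C1 (quaternary, pyrone-bearing) to C6 (CH carrying the enone). Everything rests on inserting C3 between C2 and C4 of a cyclopentene that already holds both stereocentres: dibromocarbene adds to the C2=C4 alkene and the strained bicycle opens, with loss of HBr, to the six-membered 3-bromo-2,4-diene in one operation, forming C2–C3 and C3–C4. The step exploits that C3 sits between two CH carbons while C1 carries no hydrogen, so elimination can only run towards C5. The precursor is a cyclopentene with methyl and silyloxymethyl on C1, a ketal-masked acetyl on C6 and a methyl on C5, assembled by chirality-transferring Ireland–Claisen rearrangement and ring-closing metathesis.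

Key step: step 8

Remark on the chemistry: racemic acid 5 is used, so 6–12, 14 and 15 are pairs of C5 epimers (C5 left undefined in their SMILES) that converge in step 8; five-membered-ring compounds keep the numbering C1, C2, C4, C5, C6 of the final ring, C3 being the carbon inserted in step 8.

Step 1
Reactants: 1 1-(tert-butyldimethylsilyloxy)propan-2-one; 2 1-(triphenyl-λ5-phosphanylidene)propan-2-one
Product: 3 (3E)-5-(tert-butyldimethylsilyloxy)-4-methylpent-3-en-2-one
Conditions: toluene, 110 °C
Reagents that add atoms: none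
Why: Wittig olefination of an activated α-silyloxy ketone with a stabilised acyl ylide should favour the E enone, in which acetyl lies trans to the larger silyloxymethyl group; the minor Z isomer is removed by chromatography.

Step 2
Reactants: 3 the E enone
Product: 4 (2R,3E)-5-(tert-butyldimethylsilyloxy)-4-methylpent-3-en-2-ol
Conditions: (S)-Me-CBS oxazaborolidine [(S)-1-methyl-3,3-diphenyltetrahydro-1H,3H-pyrrolo[1,2-c][1,3,2]oxazaborole] (10 mol %), catecholborane, toluene, −78 °C; then MeOH, aq. NaOH
Reagents that add atoms: none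
Why: Corey–Bakshi–Shibata reduction, in which the alkenyl group plays the large substituent so that hydride is delivered 1,2 to the face giving the R carbinol (the sense that turns acetophenone into the R alcohol).

Step 3
Reactants: 4 the R allylic alcohol; 5 3-methylpent-4-enoic acid (racemic)
Product: 6 (2R,3E)-5-(tert-butyldimethylsilyloxy)-4-methylpent-3-en-2-yl 3-methylpent-4-enoate
Conditions: DCC, 4-(dimethylamino)pyridine (10 mol %), CH2Cl2, 0 °C to rt
Reagents that add atoms: none
Why: Steglich esterification acylates the secondary allylic alcohol under neutral conditions that leave the carbinol centre and the silyl ether untouched.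

Step 4
Reactants: 6 the allylic ester
Product: 9 (2R,3S,4E)-2-(but-3-en-2-yl)-3-[(tert-butyldimethylsilyloxy)methyl]-3-methylhex-4-enoic acid, via silyl ketene acetal 7 (not isolated), via trimethylsilyl ester 8 (not isolated)
Conditions: LiN(iPr)2, THF/DMPU (2:1), −78 °C; Me3SiCl, −78 °C to rt, then 50 °C; aq. citric acid
Reagents that add atoms: none
Why: Ireland–Claisen rearrangement: enolisation in the presence of DMPU should give the Z(O) enolate and hence ketene acetal 7 with the butenyl group trans to the allylic oxygen, and the chair transition state with the carbinol methyl equatorial places the E silyloxymethyl group and the butenyl group equatorial, so the R carbinol centre is relayed into C1 (acid C3, S) and C6 (acid C2, R) while the new alkene forms as E.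

Step 5
Reactants: 9 the acid
Product: 10 (3R,4S,5E)-3-(but-3-en-2-yl)-4-[(tert-butyldimethylsilyloxy)methyl]-4-methylhept-5-en-2-one
Conditions: MeLi (3 equiv), Et2O, 0 °C to rt; inverse quench into cold aq. NH4Cl
Reagents that add atoms: methyllithium, [Li]C
Why: Double addition of methyllithium to the hindered carboxylic acid stops at the dilithium gem-diolate, which releases the methyl ketone only on work-up, so neither over-addition nor epimerisation at C6 is expected.

Step 6
Reactants: 10 the dienyl methyl ketone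
Product: 11 1-[(1R,2S)-2-[(tert-butyldimethylsilyloxy)methyl]-2,5-dimethylcyclopent-3-en-1-yl]ethan-1-one
Conditions: second-generation Grubbs catalyst RuCl2(=CHPh)(H2IMes)(PCy3) (3 mol %), CH2Cl2, 40 °C
Reagents that add atoms: none
Why: Ring-closing metathesis of the vinyl and propenyl groups closes the five-membered ring with loss of propene, helped by the quaternary centre, without touching C1 or C6; any C6 epimer carried from step 4 is removed by chromatography here.

Step 7
Reactants: 11 the cyclopentenyl methyl ketone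
Product: 12 tert-butyl{[(1S,5R)-1,4-dimethyl-5-(2-methyl-1,3-dioxolan-2-yl)cyclopent-2-en-1-yl]methoxy}dimethylsilane
Conditions: 1,2-bis(trimethylsilyloxy)ethane, Me3SiOTf (5 mol %), CH2Cl2, −78 to −20 °C; pyridine quench
Reagents that add atoms: 1,2-bis(trimethylsilyloxy)ethane, C[Si](C)(C)OCCO[Si](C)(C)C
Why: Aprotic silyl-transfer ketalisation masks the hindered methyl ketone at low temperature, where the silyl ether survives and C6 should not enolise.

Step 8
Reactants: 12 the cyclopentene ketal; 13 bromoform
Product: 16 tert-butyl{[(1R,6R)-3-bromo-1,5-dimethyl-6-(2-methyl-1,3-dioxolan-2-yl)cyclohexa-2,4-dien-1-yl]methoxy}dimethylsilane, via dibromobicyclohexane 14 (not isolated), via allylic dibromide 15 (not isolated)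
Conditions: KOtBu (in excess over 13), toluene, −15 °C to rt; then DBU, 80 °C, same flask
Reagents that add atoms: none
Why: Dibromocarbene from α-elimination of bromoform adds in a concerted cheletropic step to C2=C4 (forming C2–C3 and C3–C4) to give 14; on warming, the endo C–Br bond ionises together with disrotatory opening of the C2–C4 bond, bromide returns to the 2-bromoallyl cation to give 15, and DBU removes H-5. The closest known reaction type is the dihalocarbene ring expansion of cyclopentenes to 2-halocyclohexa-1,3-dienes. The six-membered ring arises by one-carbon ring expansion ([2+1] cycloaddition, then two-electron electrocyclic opening driven by release of cyclopropane strain), not by an exo or endo cyclisation. No stereocentre that survives is created: C2 and C4 of 14 and C4 of 15 end as sp2 carbons, so both faces of carbene attack and both C5 epimers converge, while C1 and C6 are spectators (the change of the C1 descriptor to R only reflects the priority of bromine). Chemoselectivity rests on the single alkene, with silyl ether and ketal inert to carbene and base, and regioselective elimination on the hydrogen-free quaternary C1 and the brominated C3, which leave H-5 as the only β-hydrogen. Excess alkoxide ensures that no carbene source remains when the diene appears, and 80 °C is low enough to avoid [1,5]-hydrogen shifts.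

Step 9
Reactants: 16 the bromodiene
Product: 17 tert-butyldimethyl{[(1S,6R)-1,3,5-trimethyl-6-(2-methyl-1,3-dioxolan-2-yl)cyclohexa-2,4-dien-1-yl]methoxy}silane
Conditions: MeZnCl, Pd(PPh3)4 (5 mol %), THF, rt to 45 °C
Reagents that add atoms: methylzinc chloride, C[Zn]Cl
Why: Negishi coupling of the unhindered dienyl bromide installs the C3 methyl group under neutral, mild conditions that tolerate ketal and silyl ether and keep the diene cool.

Step 10
Reactants: 17 the silyl ether
Product: 18 [(1S,6R)-1,3,5-trimethyl-6-(2-methyl-1,3-dioxolan-2-yl)cyclohexa-2,4-dien-1-yl]methanol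
Conditions: Bu4NF, THF, rt to 40 °C
Reagents that add atoms: none
Why: Fluoride-mediated desilylation frees the neopentyl alcohol while ketal and diene are inert to the basic medium.

Step 11
Reactants: 18 the primary alcohol
Product: 19 (1S,6R)-1,3,5-trimethyl-6-(2-methyl-1,3-dioxolan-2-yl)cyclohexa-2,4-diene-1-carbaldehyde
Conditions: Dess–Martin periodinane, pyridine, CH2Cl2, 0 °C to rt
Reagents that add atoms: none
Why: Buffered Dess–Martin oxidation gives an aldehyde on the quaternary C1 that has no α-hydrogen and so can neither epimerise nor move into conjugation.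

Step 12
Reactants: 19 the aldehyde; 20 methyl 2-methyl-3-oxopentanoate
Product: 22 methyl 5-hydroxy-2,4-dimethyl-3-oxo-5-[(1S,6R)-1,3,5-trimethyl-6-(2-methyl-1,3-dioxolan-2-yl)cyclohexa-2,4-dien-1-yl]pentanoate (mixture of chain diastereomers), via ketoester dianion 21 (not isolated)
Conditions: 20, NaH, THF, 0 °C; nBuLi, 0 °C; then 19, −78 to −40 °C; aq. NH4Cl
Reagents that add atoms: none
Why: Aldol addition of the γ-carbon of the β-keto ester dianion, its most nucleophilic site, to the non-enolisable aldehyde; the three new chain centres are erased in steps 13 and 14.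

Step 13
Reactants: 22 the aldol adduct
Product: 23 methyl 2,4-dimethyl-3,5-dioxo-5-[(1S,6R)-1,3,5-trimethyl-6-(2-methyl-1,3-dioxolan-2-yl)cyclohexa-2,4-dien-1-yl]pentanoate
Conditions: Dess–Martin periodinane, pyridine, CH2Cl2, rt
Reagents that add atoms: none
Why: Dess–Martin oxidation of the hindered secondary alcohol gives the 3,5-diketo ester without retro-aldol cleavage under near-neutral conditions.

Step 14
Reactants: 23 the diketo ester
Product: 24 4-hydroxy-3,5-dimethyl-6-[(1S,6R)-1,3,5-trimethyl-6-(2-methyl-1,3-dioxolan-2-yl)cyclohexa-2,4-dien-1-yl]-2H-pyran-2-one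
Conditions: DBU, toluene, rt to 60 °C; aq. citric acid
Reagents that add atoms: none
Why: Base-mediated lactonisation, in which the enolate oxygen of the C5 ketone attacks the ester in a 6-exo-trig acyl substitution with loss of methanol, the standard closure of triketide esters to 4-hydroxy-2-pyranones.

Step 15
Reactants: 24 the hydroxypyranone
Product: 25 2-methoxy-3,5-dimethyl-6-[(1S,6R)-1,3,5-trimethyl-6-(2-methyl-1,3-dioxolan-2-yl)cyclohexa-2,4-dien-1-yl]-4H-pyran-4-one
Conditions: MeOTf, 2,6-di-tert-butyl-4-methylpyridine, CH2Cl2, 0 °C to rt; aq. NaHCO3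
Reagents that add atoms: methyl trifluoromethanesulfonate, COS(=O)(=O)C(F)(F)F
Why: O-Methylation under neutral conditions takes place at the lactone carbonyl oxygen, the most nucleophilic site of the neutral hydroxypyranone, and loss of the proton from the 4-hydroxypyrylium ion gives the 2-methoxy-4-pyranone, while the hindered pyridine buffers the triflic acid so that diene and ketal survive.

Step 16
Reactants: 25 the methoxypyranone ketal
Product: 26 6-[(1S,6R)-6-acetyl-1,3,5-trimethylcyclohexa-2,4-dien-1-yl]-2-methoxy-3,5-dimethyl-4H-pyran-4-one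
Conditions: pyridinium p-toluenesulfonate, acetone/H2O, 45 °C
Reagents that add atoms: water, O
Why: Mild acid-catalysed ketal hydrolysis, at an acidity too low to enolise the β,γ-unsaturated ketone, so that C6 should keep its configuration; 26 is used at once.

Step 17
Reactants: 26 the methyl ketone; 27 prop-1-yn-1-ylmagnesium bromide
Product: 28 6-[(1S,6R)-6-(2-hydroxypent-3-yn-2-yl)-1,3,5-trimethylcyclohexa-2,4-dien-1-yl]-2-methoxy-3,5-dimethyl-4H-pyran-4-one (both carbinol epimers)
Conditions: LaCl3·2LiCl (30 mol %), THF, −40 to 0 °C; aq. NH4Cl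
Reagents that add atoms: none
Why: 1,2-Addition of a weakly basic alkynyl Grignard reagent to the ketone, which is far more electrophilic than the doubly vinylogous ester carbonyl of the pyranone, with the lanthanum salt favouring addition over enolisation; the new carbinol centre is lost in step 18.

Step 18
Reactants: 28 the tertiary propargylic alcohol
Product: 29 2-methoxy-3,5-dimethyl-6-{(1S,6S)-1,3,5-trimethyl-6-[(2E)-4-oxopent-2-en-2-yl]cyclohexa-2,4-dien-1-yl}-4H-pyran-4-one (target)
Conditions: ReOCl3(OPPh3)(SMe2) (5 mol %), 1,2-dimethoxyethane, rt to 40 °C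
Reagents that add atoms: none
Why: Meyer–Schuster rearrangement through an oxo-rhenium propargyl ester and its [3,3] shift to the allenolate, a neutral pathway that avoids free cations and π-acid activation of the alkyne next to the diene; the E enone, with acetyl anti to the ring, is the expected thermodynamic product (the C6 descriptor changes to S only through substituent priorities).

Compound list
1 | 1-(tert-butyldimethylsilyloxy)propan-2-one | CC(=O)CO[Si](C)(C)C(C)(C)C | starting material
2 | 1-(triphenyl-λ5-phosphanylidene)propan-2-one | CC(=O)C=P(c1ccccc1)(c1ccccc1)c1ccccc1 | starting material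
3 | (3E)-5-(tert-butyldimethylsilyloxy)-4-methylpent-3-en-2-one | CC(=O)/C=C(\C)CO[Si](C)(C)C(C)(C)C | intermediate
4 | (2R,3E)-5-(tert-butyldimethylsilyloxy)-4-methylpent-3-en-2-ol | C[C@@H](O)/C=C(\C)CO[Si](C)(C)C(C)(C)C | intermediate
5 | 3-methylpent-4-enoic acid (racemic) | C=CC(C)CC(=O)O | starting material
6 | (2R,3E)-5-(tert-butyldimethylsilyloxy)-4-methylpent-3-en-2-yl 3-methylpent-4-enoate (both epimers at acyl C3) | C=CC(C)CC(=O)O[C@H](C)/C=C(\C)CO[Si](C)(C)C(C)(C)C | intermediate
7 | Z(O) trimethylsilyl ketene acetal of 6 (butenyl cis to OSiMe3) | C=CC(C)/C=C(\O[Si](C)(C)C)O[C@H](C)/C=C(\C)CO[Si](C)(C)C(C)(C)C | intermediate (not isolated)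
8 | trimethylsilyl ester of acid 9 | CC(C)(C)[Si](C)(C)OC[C@@]([C@H](C(=O)O[Si](C)(C)C)C(C)C=C)(C)/C=C/C | intermediate (not isolated)
9 | (2R,3S,4E)-2-(but-3-en-2-yl)-3-[(tert-butyldimethylsilyloxy)methyl]-3-methylhex-4-enoic acid | CC(C)(C)[Si](C)(C)OC[C@@]([C@H](C(=O)O)C(C)C=C)(C)/C=C/C | intermediate
10 | (3R,4S,5E)-3-(but-3-en-2-yl)-4-[(tert-butyldimethylsilyloxy)methyl]-4-methylhept-5-en-2-one | CC(C)(C)[Si](C)(C)OC[C@@]([C@H](C(C)=O)C(C)C=C)(C)/C=C/C | intermediate
11 | 1-[(1R,2S)-2-[(tert-butyldimethylsilyloxy)methyl]-2,5-dimethylcyclopent-3-en-1-yl]ethan-1-one (silyloxymethyl and acetyl cis) | CC(C)(C)[Si](C)(C)OC[C@@]1(C)C=CC(C)[C@H]1C(C)=O | intermediate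
12 | tert-butyl{[(1S,5R)-1,4-dimethyl-5-(2-methyl-1,3-dioxolan-2-yl)cyclopent-2-en-1-yl]methoxy}dimethylsilane (silyloxymethyl and dioxolanyl cis; key-step precursor) | CC(C)(C)[Si](C)(C)OC[C@@]1(C)C=CC(C)[C@H]1C2(C)OCCO2 | intermediate
13 | bromoform | BrC(Br)Br | starting material
14 | 6,6-dibromobicyclo[3.1.0]hexane adduct of 12 (CBr2 bridging C2 and C4) | CC(C)(C)[Si](C)(C)OC[C@@]1(C)C2C(C(C)[C@H]1C3(C)OCCO3)C2(Br)Br | intermediate (not isolated)
15 | 3,4-dibromocyclohex-2-ene (allylic bromide at C4, vinyl bromide at C3) | CC(C)(C)[Si](C)(C)OC[C@@]1(C)C=C(Br)C(Br)C(C)[C@H]1C2(C)OCCO2 | intermediate (not isolated)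
16 | tert-butyl{[(1R,6R)-3-bromo-1,5-dimethyl-6-(2-methyl-1,3-dioxolan-2-yl)cyclohexa-2,4-dien-1-yl]methoxy}dimethylsilane | CC(C)(C)[Si](C)(C)OC[C@@]1(C)C=C(Br)C=C(C)[C@H]1C2(C)OCCO2 | intermediate
17 | tert-butyldimethyl{[(1S,6R)-1,3,5-trimethyl-6-(2-methyl-1,3-dioxolan-2-yl)cyclohexa-2,4-dien-1-yl]methoxy}silane | CC(C)(C)[Si](C)(C)OC[C@@]1(C)C=C(C)C=C(C)[C@H]1C2(C)OCCO2 | intermediate
18 | [(1S,6R)-1,3,5-trimethyl-6-(2-methyl-1,3-dioxolan-2-yl)cyclohexa-2,4-dien-1-yl]methanol | OC[C@@]1(C)C=C(C)C=C(C)[C@H]1C2(C)OCCO2 | intermediate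
19 | (1S,6R)-1,3,5-trimethyl-6-(2-methyl-1,3-dioxolan-2-yl)cyclohexa-2,4-diene-1-carbaldehyde | O=C[C@@]1(C)C=C(C)C=C(C)[C@H]1C2(C)OCCO2 | intermediate
20 | methyl 2-methyl-3-oxopentanoate | CCC(=O)C(C)C(=O)OC | starting material
21 | sodium lithium dianion of 20 (C2 and C4 deprotonated) | COC(=O)[C-](C)C(=O)[CH-]C.[Na+].[Li+] | intermediate (not isolated)
22 | methyl 5-hydroxy-2,4-dimethyl-3-oxo-5-[(1S,6R)-1,3,5-trimethyl-6-(2-methyl-1,3-dioxolan-2-yl)cyclohexa-2,4-dien-1-yl]pentanoate (chain diastereomers) | COC(=O)C(C)C(=O)C(C)C(O)[C@@]1(C)C=C(C)C=C(C)[C@H]1C2(C)OCCO2 | intermediate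
23 | methyl 2,4-dimethyl-3,5-dioxo-5-[(1S,6R)-1,3,5-trimethyl-6-(2-methyl-1,3-dioxolan-2-yl)cyclohexa-2,4-dien-1-yl]pentanoate | COC(=O)C(C)C(=O)C(C)C(=O)[C@@]1(C)C=C(C)C=C(C)[C@H]1C2(C)OCCO2 | intermediate
24 | 4-hydroxy-3,5-dimethyl-6-[(1S,6R)-1,3,5-trimethyl-6-(2-methyl-1,3-dioxolan-2-yl)cyclohexa-2,4-dien-1-yl]-2H-pyran-2-one | O=c1oc([C@@]2(C)C=C(C)C=C(C)[C@H]2C3(C)OCCO3)c(C)c(O)c1C | intermediate
25 | 2-methoxy-3,5-dimethyl-6-[(1S,6R)-1,3,5-trimethyl-6-(2-methyl-1,3-dioxolan-2-yl)cyclohexa-2,4-dien-1-yl]-4H-pyran-4-one | COc1oc([C@@]2(C)C=C(C)C=C(C)[C@H]2C3(C)OCCO3)c(C)c(=O)c1C | intermediate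
26 | 6-[(1S,6R)-6-acetyl-1,3,5-trimethylcyclohexa-2,4-dien-1-yl]-2-methoxy-3,5-dimethyl-4H-pyran-4-one | COc1oc([C@@]2(C)C=C(C)C=C(C)[C@H]2C(C)=O)c(C)c(=O)c1C | intermediate
27 | prop-1-yn-1-ylmagnesium bromide | CC#C[Mg]Br | starting material
28 | 6-[(1S,6R)-6-(2-hydroxypent-3-yn-2-yl)-1,3,5-trimethylcyclohexa-2,4-dien-1-yl]-2-methoxy-3,5-dimethyl-4H-pyran-4-one (both carbinol epimers) | COc1oc([C@@]2(C)C=C(C)C=C(C)[C@H]2C(C)(O)C#CC)c(C)c(=O)c1C | intermediate
29 | 2-methoxy-3,5-dimethyl-6-{(1S,6S)-1,3,5-trimethyl-6-[(2E)-4-oxopent-2-en-2-yl]cyclohexa-2,4-dien-1-yl}-4H-pyran-4-one | COc1oc([C@@]2(C)C=C(C)C=C(C)[C@H]2/C(C)=C/C(C)=O)c(C)c(=O)c1C | target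

Total step count: 18. Longest linear sequence: 18 steps (1 to 29); 2, 5, 13, 20 and 27 are purchased partners.

Steps most likely to fail

1. Step 8. What may go wrong: slow carbene transfer to an alkene shielded by the quaternary C1 and the C5 methyl; interception of the allyl cation by the neighbouring ketal oxygen; a thermal [1,5]-hydrogen shift that would move H-6. The fallback sets out from 12 and returns at 17. Dichlorocarbene generated under phase-transfer conditions (CHCl3, 50% aq. NaOH, BnEt3NCl), the most forcing carbene source for hindered alkenes, should give the isolable 6,6-dichlorobicyclo[3.1.0]hexane F1. Silver-assisted ionisation (AgBF4, 2,6-di-tert-butylpyridine, 1,2-dichloroethane, 50 °C) without a nucleophilic counter-ion lets the cation lose H-5 directly to the 3-chloro-2,4-diene F2. Nickel-catalysed Kumada coupling (MeMgBr, NiCl2(Ph2PCH2CH2CH2PPh2), THF, rt) then gives 17.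

2. Step 4. What may go wrong: incomplete control of enolate geometry in the amide-base enolisation, so that part of the material rearranges through the E(O) ketene acetal to the C6 epimer, which is hard to separate while C5 epimers are also present. The fallback sets out from 6 and returns at 9. Soft enolisation with Bu2BOTf and iPr2NEt (CH2Cl2, −78 °C) deprotonates the boron-complexed ester to the Z(O) dibutylboron ketene acetal F3. On warming to rt this should rearrange through the same chair to the dibutylboryl ester F4, which aqueous work-up hydrolyses to 9.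

3. Step 18. What may go wrong: ionisation of the tertiary propargylic alcohol with loss of H-6 or of a methyl hydrogen (enyne formation), cyclisation of the alkyne onto the ring diene, or poor E/Z control. The fallback sets out from 26 and returns at 29. (Z)-2-Ethoxyvinyllithium (from (Z)-1-bromo-2-ethoxyethene and tBuLi, THF, −78 °C) adds to the ketone to give the ethoxyvinyl carbinol F5. Dilute aqueous oxalic acid in THF converts it by allylic transposition and enol-ether hydrolysis into the (E)-enal F6. MeMgBr (THF, −78 °C) gives the allylic alcohol F7, and MnO2 (CH2Cl2, rt) oxidises it to 29.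

Further compounds
F1 | step 8 | 6,6-dichlorobicyclo[3.1.0]hexane adduct of 12 | CC(C)(C)[Si](C)(C)OC[C@@]1(C)C2C(C(C)[C@H]1C3(C)OCCO3)C2(Cl)Cl
F2 | step 8 | tert-butyl{[3-chloro-1,5-dimethyl-6-(2-methyl-1,3-dioxolan-2-yl)cyclohexa-2,4-dien-1-yl]methoxy}dimethylsilane (C1 and C6 as in 16) | CC(C)(C)[Si](C)(C)OC[C@@]1(C)C=C(Cl)C=C(C)[C@H]1C2(C)OCCO2
F3 | step 4 | Z(O) dibutylboron ketene acetal of 6 | C=CC(C)/C=C(\OB(CCCC)CCCC)O[C@H](C)/C=C(\C)CO[Si](C)(C)C(C)(C)C
F4 | step 4 | dibutylboryl ester of acid 9 | CC(C)(C)[Si](C)(C)OC[C@@]([C@H](C(=O)OB(CCCC)CCCC)C(C)C=C)(C)/C=C/C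
F5 | step 18 | 6-[6-((3Z)-4-ethoxy-2-hydroxybut-3-en-2-yl)-1,3,5-trimethylcyclohexa-2,4-dien-1-yl]-2-methoxy-3,5-dimethyl-4H-pyran-4-one (ring centres as in 26) | COc1oc([C@@]2(C)C=C(C)C=C(C)[C@H]2C(C)(O)/C=C\OCC)c(C)c(=O)c1C
F6 | step 18 | (2E)-3-[6-(6-methoxy-3,5-dimethyl-4-oxo-4H-pyran-2-yl)-2,4,6-trimethylcyclohexa-2,4-dien-1-yl]but-2-enal (ring centres as in 29) | COc1oc([C@@]2(C)C=C(C)C=C(C)[C@H]2/C(C)=C/C=O)c(C)c(=O)c1C
F7 | step 18 | 6-[6-((2E)-4-hydroxypent-2-en-2-yl)-1,3,5-trimethylcyclohexa-2,4-dien-1-yl]-2-methoxy-3,5-dimethyl-4H-pyran-4-one (ring centres as in 29, both carbinol epimers) | COc1oc([C@@]2(C)C=C(C)C=C(C)[C@H]2/C(C)=C/C(C)O)c(C)c(=O)c1C
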